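**Plan**

Retrosynthesis: the two benzyl ethers and the 7-O-methyl group are removed first; then O1–C2 of the pyranone and C4a–C8a of ring A are cut together, which unrolls rings A and C into one open chain, methyl 9-aryl-3,5,7,9-tetraoxononanoate 15.
Enabling feature: C8a–C8–C7–C6–C5–C4a of ring A and C4–C3–C2 of ring C are nine consecutive carbons with oxygen on every second one (C8a, C7, C5, C4, C2), that is, a phloroglucinol ring A fused to a 1,3-dicarbonyl unit that ends at the ring B carbon C1'.
The chain is cut further at C2–C3 (aroylation by a ring B benzoate) and at C8–C8a (carboxylation), leaving heptane-2,4,6-trione (C3 to C8) from 2,6-dimethyl-4-pyranone.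
Forward: ring B ester 7 is made from 2,3-dimethoxyphenol; the triketone is aroylated, carboxylated and esterified; one operation then closes ring A (Claisen) and ring C (cyclodehydration); 7-O-methylation and hydrogenolysis finish.
Stereochemistry: the target has no stereocentre and no configured double bond, so nothing has to be set.

Key step: step 10

Remark: polycarbonyl compounds are named and drawn as keto tautomers and polyanions as lithium or barium enolates, although each is an enol or chelate mixture in practice.

**Route**

Step 1
Reactants: 1 2,3-dimethoxyphenol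
Product: 2 2,3-dimethoxy-1,4-benzoquinone
Conditions: (KSO3)2NO (2.2 equiv), KH2PO4 buffer, H2O/acetone, 0 °C to rt
Reagents that add atoms: potassium nitrosodisulfonate (Fremy's salt), [K+].[K+].[O]N(S(=O)(=O)[O-])S(=O)(=O)[O-]
Why: Teuber oxidation, in which the nitroxyl radical removes the phenolic hydrogen and a second equivalent delivers oxygen to the free para carbon, so a phenol with an open para position should give the para-quinone.

Step 2
Reactants: 2 2,3-dimethoxy-1,4-benzoquinone
Product: 3 2,3-dimethoxybenzene-1,4-diol
Conditions: Na2S2O4, EtOAc/H2O, rt, under N2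
Reagents that add atoms: none
Why: Dithionite reduction of a quinone to its hydroquinone is fast and leaves the methyl ethers untouched.

Step 3
Reactants: 3 2,3-dimethoxybenzene-1,4-diol
Product: 4 1,4-bis(benzyloxy)-2,3-dimethoxybenzene
Conditions: BnBr (2.4 equiv), K2CO3, DMF, rt, under N2
Reagents that add atoms: benzyl bromide, BrCc1ccccc1
Why: Williamson ether synthesis on both phenoxides installs base-stable benzyl ethers that survive the later polyanion chemistry and can be removed without touching the methyl ethers.

Step 4
Reactants: 4 1,4-bis(benzyloxy)-2,3-dimethoxybenzene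
Product: 5 1,4-bis(benzyloxy)-5-bromo-2,3-dimethoxybenzene
Conditions: NBS (1.0 equiv), MeCN, 0 °C to rt, dark
Reagents that add atoms: N-bromosuccinimide, O=C1CCC(=O)N1Br
Why: Electrophilic aromatic bromination, where the two free positions are equivalent by symmetry, each is ortho to a benzyloxy and para to a methoxy group, and the first bromine deactivates the ring against a second.

Step 5
Reactants: 5 1,4-bis(benzyloxy)-5-bromo-2,3-dimethoxybenzene
Product: 7 methyl 2,5-bis(benzyloxy)-3,4-dimethoxybenzoate, via [2,5-bis(benzyloxy)-3,4-dimethoxyphenyl]lithium 6 (not isolated)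
Conditions: n-BuLi (1.05 equiv), THF, −78 °C; then cannulated into ClCO2Me (3 equiv), THF, −78 °C
Reagents that add atoms: methyl chloroformate, COC(=O)Cl
Why: Bromine–lithium exchange is faster at −78 °C than benzylic deprotonation, and inverse addition of the aryllithium to excess chloroformate should stop the acylation at the ester.

Step 6
Reactants: 8 2,6-dimethyl-4H-pyran-4-one
Product: 10 heptane-2,4,6-trione, via barium heptane-2,4,6-trione dienolate 9 (not isolated)
Conditions: Ba(OH)2·8H2O, H2O, 60 °C then rt; then 2 M HCl, 0 °C, Et2O extraction; used at once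
Reagents that add atoms: barium hydroxide, [Ba+2].[OH-].[OH-]
Why: Hydroxide adds to C2 of the pyranone and the ring opens by retro-oxa-Michael cleavage, precipitation of the barium salt drives the equilibrium, and cold acidification should release the triketone before it recloses.

Step 7
Reactants: 10 heptane-2,4,6-trione; 7 methyl 2,5-bis(benzyloxy)-3,4-dimethoxybenzoate
Product: 12 1-[2,5-bis(benzyloxy)-3,4-dimethoxyphenyl]octane-1,3,5,7-tetraone, via trilithium heptane-2,4,6-trione trianion 11 (not isolated)
Conditions: 10 (2 equiv), LiN(iPr)2 (6.2 equiv), THF, 0 °C; then 7 (1 equiv), 0 °C to rt; cold 1 M HCl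
Reagents that add atoms: none
Why: Claisen-type acylation of a 1,3,5-triketone trianion by an aromatic ester takes place at the terminal, last-formed and most nucleophilic carbanion, and the second equivalent of trianion absorbs the acidic proton of the product.

Step 8
Reactants: 12 1-[2,5-bis(benzyloxy)-3,4-dimethoxyphenyl]octane-1,3,5,7-tetraone
Product: 14 9-[2,5-bis(benzyloxy)-3,4-dimethoxyphenyl]-3,5,7,9-tetraoxononanoic acid, via tetralithium aryloctanetetraone tetraanion 13 (not isolated)
Conditions: LiN(iPr)2 (4.5 equiv), THF, 0 °C; then CO2 (g), −78 to 0 °C; cold 1 M HCl, Et2O, kept below 5 °C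
Reagents that add atoms: carbon dioxide, O=C=O
Why: Carboxylation of a poly-beta-ketone polyanion occurs at the terminal methyl carbanion, the only site not stabilised by two carbonyl groups, and cold work-up should limit decarboxylation of the beta-keto acid.

Step 9
Reactants: 14 9-[2,5-bis(benzyloxy)-3,4-dimethoxyphenyl]-3,5,7,9-tetraoxononanoic acid
Product: 15 methyl 9-[2,5-bis(benzyloxy)-3,4-dimethoxyphenyl]-3,5,7,9-tetraoxononanoate
Conditions: CH2N2 (1.05 equiv), Et2O, −10 to 0 °C, 5 min; AcOH quench
Reagents that add atoms: diazomethane, C=[N+]=[N-]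
Why: Diazomethane esterification, in which the carboxylic acid protonates the reagent far faster than the hydrogen-bonded enols do, so brief exposure to one equivalent should methylate only the carboxyl group.

Step 10
Reactants: 15 methyl 9-[2,5-bis(benzyloxy)-3,4-dimethoxyphenyl]-3,5,7,9-tetraoxononanoate
Product: 17 2-[2,5-bis(benzyloxy)-3,4-dimethoxyphenyl]-5,7-dihydroxy-4H-chromen-4-one, via aroylacetylphloroglucinol 16 (not isolated)
Conditions: Mg(OMe)2 (8 equiv), dry MeOH, 65 °C; then HCl/MeOH to pH 1, 60 °C
Reagents that add atoms: none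
Why: Mg(OMe)2 ties the C3/C5 and C7/C9 diketone pairs of the chain into magnesium enolate chelates, so the central carbon C6 (future C4a) is the carbanion lying six atoms from the ester carbon C1 (future C8a) and adds to it in a 6-exo-trig Claisen (Dieckmann-type) condensation; expulsion of methoxide and tautomerisation of the cyclic triketone then deliver the aromatic acylphloroglucinol 16 as its magnesium chelate. On acidification an ortho hydroxyl of 16 adds to the aroyl carbonyl (future C2) in a 6-exo-trig closure and the resulting 2-hydroxychromanone loses water to give the pyranone ring. The closest known reaction type is the Claisen-type cyclisation of 3,5,7-triketo and 3,5,7,9-tetraketo esters to acylphloroglucinols, whose 1,3-diketone side chains cyclodehydrate to chromones. No stereocentre is formed. The selectivity required is Claisen folding over the aldol folds (C2 onto the C7 ketone, C8 onto C3, C4 onto C9); it should be secured by the anhydrous magnesium alkoxide medium, in which the ketones are masked as chelated enolates while the ester remains the carbonyl acceptor and its reaction is made irreversible by aromatisation, and by the aroyl carbonyl being a reluctant acceptor because of its ortho benzyloxy group and electron-rich ring. Because the 2'-oxygen is benzylated only a ring A hydroxyl can close onto C2, and the two ortho hydroxyls of the symmetric phloroglucinol lead to the same flavone.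

Step 11
Reactants: 17 2-[2,5-bis(benzyloxy)-3,4-dimethoxyphenyl]-5,7-dihydroxy-4H-chromen-4-one
Product: 18 2-[2,5-bis(benzyloxy)-3,4-dimethoxyphenyl]-5-hydroxy-7-methoxy-4H-chromen-4-one
Conditions: Me2SO4 (1.05 equiv), K2CO3, acetone, 56 °C
Reagents that add atoms: dimethyl sulfate, COS(=O)(=O)OC
Why: Williamson O-methylation should be selective for the 7-hydroxyl, the more acidic vinylogous acid, while the 5-hydroxyl is held in a hydrogen bond to the C4 carbonyl and reacts much more slowly.

Step 12
Reactants: 18 2-[2,5-bis(benzyloxy)-3,4-dimethoxyphenyl]-5-hydroxy-7-methoxy-4H-chromen-4-one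
Product: 19 2-(2,5-dihydroxy-3,4-dimethoxyphenyl)-5-hydroxy-7-methoxy-4H-chromen-4-one (CNP0170944.0)
Conditions: H2 (1 atm), 10% Pd/C, EtOAc/MeOH, rt; filtered and concentrated under Ar
Reagents that add atoms: none
Why: Catalytic hydrogenolysis cleaves the two aryl benzyl ethers under neutral conditions that leave the methyl ethers and the conjugated pyranone double bond intact, and exclusion of air protects the liberated hydroquinone.

**Compound list**

1 | 2,3-dimethoxyphenol | COc1cccc(O)c1OC | starting material
2 | 2,3-dimethoxy-1,4-benzoquinone | COC1=C(OC)C(=O)C=CC1=O | intermediate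
3 | 2,3-dimethoxybenzene-1,4-diol | COc1c(O)ccc(O)c1OC | intermediate
4 | 1,4-bis(benzyloxy)-2,3-dimethoxybenzene | COc1c(OC)c(OCc2ccccc2)ccc1OCc3ccccc3 | intermediate
5 | 1,4-bis(benzyloxy)-5-bromo-2,3-dimethoxybenzene | Brc1cc(OCc2ccccc2)c(OC)c(OC)c1OCc3ccccc3 | intermediate
6 | [2,5-bis(benzyloxy)-3,4-dimethoxyphenyl]lithium | [Li]c1cc(OCc2ccccc2)c(OC)c(OC)c1OCc3ccccc3 | intermediate
7 | methyl 2,5-bis(benzyloxy)-3,4-dimethoxybenzoate | COC(=O)c1cc(OCc2ccccc2)c(OC)c(OC)c1OCc3ccccc3 | intermediate
8 | 2,6-dimethyl-4H-pyran-4-one | Cc1cc(=O)cc(C)o1 | starting material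
9 | barium dienolate of heptane-2,4,6-trione | [Ba+2].CC(=O)C=C([O-])C=C(C)[O-] | intermediate
10 | heptane-2,4,6-trione | CC(=O)CC(=O)CC(C)=O | intermediate
11 | trilithium trianion of heptane-2,4,6-trione | [Li+].[Li+].[Li+].C=C([O-])C=C([O-])C=C(C)[O-] | intermediate
12 | 1-[2,5-bis(benzyloxy)-3,4-dimethoxyphenyl]octane-1,3,5,7-tetraone | CC(=O)CC(=O)CC(=O)CC(=O)c1cc(OCc2ccccc2)c(OC)c(OC)c1OCc3ccccc3 | intermediate
13 | tetralithium tetraanion of 1-[2,5-bis(benzyloxy)-3,4-dimethoxyphenyl]octane-1,3,5,7-tetraone | [Li+].[Li+].[Li+].[Li+].C=C([O-])C=C([O-])C=C([O-])C=C([O-])c1cc(OCc2ccccc2)c(OC)c(OC)c1OCc3ccccc3 | intermediate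
14 | 9-[2,5-bis(benzyloxy)-3,4-dimethoxyphenyl]-3,5,7,9-tetraoxononanoic acid | OC(=O)CC(=O)CC(=O)CC(=O)CC(=O)c1cc(OCc2ccccc2)c(OC)c(OC)c1OCc3ccccc3 | intermediate
15 | methyl 9-[2,5-bis(benzyloxy)-3,4-dimethoxyphenyl]-3,5,7,9-tetraoxononanoate | COC(=O)CC(=O)CC(=O)CC(=O)CC(=O)c1cc(OCc2ccccc2)c(OC)c(OC)c1OCc3ccccc3 | intermediate
16 | 1-[2,5-bis(benzyloxy)-3,4-dimethoxyphenyl]-3-(2,4,6-trihydroxyphenyl)propane-1,3-dione | Oc1cc(O)c(C(=O)CC(=O)c2cc(OCc3ccccc3)c(OC)c(OC)c2OCc4ccccc4)c(O)c1 | intermediate
17 | 2-[2,5-bis(benzyloxy)-3,4-dimethoxyphenyl]-5,7-dihydroxy-4H-chromen-4-one | Oc1cc(O)c2c(=O)cc(-c3cc(OCc4ccccc4)c(OC)c(OC)c3OCc5ccccc5)oc2c1 | intermediate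
18 | 2-[2,5-bis(benzyloxy)-3,4-dimethoxyphenyl]-5-hydroxy-7-methoxy-4H-chromen-4-one | COc1cc(O)c2c(=O)cc(-c3cc(OCc4ccccc4)c(OC)c(OC)c3OCc5ccccc5)oc2c1 | intermediate
19 | 2-(2,5-dihydroxy-3,4-dimethoxyphenyl)-5-hydroxy-7-methoxy-4H-chromen-4-one (CNP0170944.0) | COc1cc(O)c2c(=O)cc(-c3cc(O)c(OC)c(OC)c3O)oc2c1 | target

**Step count**

Total step count: 12.
Longest linear sequence: 11 steps (steps 1 to 5, then 7 to 12, from 2,3-dimethoxyphenol); step 6 is a one-step branch that joins at step 7.

**Steps most likely to fail**

Step 10. The chain may fold through an aldol mode (the ester alpha-carbon onto the C7 ketone, or C8 onto C3) instead of the Claisen mode, and traces of water may saponify the ester or lactonise the terminus to a 4-hydroxy-2-pyranone, taking the acceptor out of play. The fallback replaces chain folding by aroylation of a preformed ring A ketone and sets out from 7. Saponification of 7 (KOH, MeOH/H2O) should give 2,5-bis(benzyloxy)-3,4-dimethoxybenzoic acid F1, which oxalyl chloride with catalytic DMF in CH2Cl2 converts into 2,5-bis(benzyloxy)-3,4-dimethoxybenzoyl chloride F2. Commercial 2,4,6-trihydroxyacetophenone is treated with LiN(SiMe3)2 (4.2 equiv) in THF at −78 °C to form the tetralithium salt of 2,4,6-trihydroxyacetophenone F3, whose enolate carbon is aroylated by F2 to give diketone 16. Acid cyclodehydration as in the second stage of step 10 then returns the route at 17.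

Step 8. The fourth deprotonation may be incomplete, so that carboxylation stalls, and the free polyketo acid may decarboxylate or cyclise during acidic work-up; enol O-methylation in step 9 adds to the loss. The fallback reverses the order of chain assembly so that the carboxyl carbon is in place as an ester before the aryl group arrives, and it sets out from 10. Trianion 11 is acylated with dimethyl carbonate to give methyl 3,5,7-trioxooctanoate F4. LiN(iPr)2 (4.2 equiv) in THF at 0 °C converts F4 into the tetralithium tetraanion of methyl 3,5,7-trioxooctanoate F5, which is aroylated at its terminal carbanion by ester 7. This comes back to the route directly at 15, bypassing 12 and 14 and avoiding both the free acid and diazomethane.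

Step 7. Acylation by the ortho-substituted, electron-rich ester may be slow enough for proton transfer between product and trianion, self-condensation of the triketone and its reclosure to the pyranone to take over. The fallback builds the chain two carbons at a time from the aryl end through a stable, purifiable triketone, and it sets out from 7. Pentane-2,4-dione and LiN(iPr)2 (2.1 equiv) in THF give the dilithium dianion of pentane-2,4-dione F6, a small and strongly nucleophilic partner whose terminal carbanion is aroylated by 7 to give 1-[2,5-bis(benzyloxy)-3,4-dimethoxyphenyl]hexane-1,3,5-trione F7. LiN(iPr)2 (3.2 equiv) then forms the trilithium trianion of 1-[2,5-bis(benzyloxy)-3,4-dimethoxyphenyl]hexane-1,3,5-trione F8, which is acetylated at the terminal carbon with N-methoxy-N-methylacetamide. This comes back to the route at 12.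

**Further compounds**

F1 | step 10 | 2,5-bis(benzyloxy)-3,4-dimethoxybenzoic acid | OC(=O)c1cc(OCc2ccccc2)c(OC)c(OC)c1OCc3ccccc3
F2 | step 10 | 2,5-bis(benzyloxy)-3,4-dimethoxybenzoyl chloride | ClC(=O)c1cc(OCc2ccccc2)c(OC)c(OC)c1OCc3ccccc3
F3 | step 10 | tetralithium salt of 2,4,6-trihydroxyacetophenone | [Li+].[Li+].[Li+].[Li+].C=C([O-])c1c([O-])cc([O-])cc1[O-]
F4 | step 8 | methyl 3,5,7-trioxooctanoate | COC(=O)CC(=O)CC(=O)CC(C)=O
F5 | step 8 | tetralithium tetraanion of methyl 3,5,7-trioxooctanoate | [Li+].[Li+].[Li+].[Li+].C=C([O-])C=C([O-])C=C([O-])C=C([O-])OC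
F6 | step 7 | dilithium dianion of pentane-2,4-dione | [Li+].[Li+].C=C([O-])C=C(C)[O-]
F7 | step 7 | 1-[2,5-bis(benzyloxy)-3,4-dimethoxyphenyl]hexane-1,3,5-trione | CC(=O)CC(=O)CC(=O)c1cc(OCc2ccccc2)c(OC)c(OC)c1OCc3ccccc3
F8 | step 7 | trilithium trianion of 1-[2,5-bis(benzyloxy)-3,4-dimethoxyphenyl]hexane-1,3,5-trione | [Li+].[Li+].[Li+].C=C([O-])C=C([O-])C=C([O-])c1cc(OCc2ccccc2)c(OC)c(OC)c1OCc3ccccc3
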